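If the electrophile stops falling while the nucleophile fed should still carry it further, look first at the free base.

in all of them: electrophile 0.082 M; protic impurity 0.0164 M

| run | nucleophile | free base | remark | time |
|---|---|---|---|---|
| south-east | 0.74 equiv (fed, over 15 h) | 0.50 equiv | run made earlier |  |
| autumn | 1.10 equiv (fed, over 15 h) | 0.500 equiv |  | 3.0 d |
| noon | 1.10 equiv (fed, over 15 h) | 0.750 equiv |  | 3.0 d |

south-east run (percent of the electrophile charged)

| time / h | electrophile / % | product / % |
|---|---|---|
| 6.00 | 78 | 19 |
| 12.0 | 58 | 39 |
| 20.0 | 45 | 49 |
| 25.0 | 41 | 57 |

(each reading ± 1.5 percentage points)

- a reading or a percentage of product counts all its forms, free or not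
- no earlier run changes the charge of free base; that part of a forecast is a guess

- part of the electrophile that has reacted at the end, autumn
- part of the electrophile that has reacted at the end, noon
- what raising the equivalents of free base from its lowest to its highest value here does to the part of the electrophile that has reacted (changes below 5 percentage points count as none) (it falls / it rises / no change)

Two of us stood at the board over the south-east run. By 25.0 h, later than the end of its feed, the readings show 59.0% of its electrophile gone, and the fall has slowed.

The first said that of 0.74 equiv of nucleophile fed, 0.150 equiv went elsewhere, and the protic impurity, charged at 0.200 equiv, can account for that. So autumn and noon alike have a nucleophile budget, the charge less the impurity, of 0.900 equiv, whatever the free base.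

The second supposed that each electrophile reacting sets free one acid. Free base takes that acid up to its charge, but beyond it the acid takes a nucleophile too, so each further electrophile costs two nucleophile. Let the stall level be half the sum of the nucleophile and free base equivalents, or the nucleophile charge if that is smaller (the limiting reagent); for autumn it is 0.800 equiv. South-east gives 0.620 equiv, also near the reading, so that run leaves the dispute open, since it has one charge of free base.

Noon gives 0.925 equiv. No earlier run changes the charge of free base, so siding with the second is my guess: autumn near its stall level, which lies lower than the budget, noon near the budget, and a rise with free base.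

The forecast sides with the first, with 88% for autumn, 89% for noon and no change: “Its effect is untested, so I guess no change”.

The flasks give 77.1% for autumn and 86.1% for noon: it rises, by 9 percentage points.

    free base + product ⇌ idle adduct, settled at all times (K = 32.0 M⁻¹)
    electrophile + nucleophile → acid set free + product (k = 9.50 M⁻¹ h⁻¹)
    free base ⇌ dormant form (K = 0.780, k = 0.0710 h⁻¹)
    nucleophile + protic impurity → quenched reagent (k = 3.60 M⁻¹ h⁻¹)
    acid set free + free base ⇌ salt of the base, settled at all times (K = 1.70 × 10⁵ M⁻¹)
    nucleophile + acid set free ⇌ protonated nucleophile, settled at all times (K = 47000 M⁻¹)

At the end of autumn, free base stands at 0.205% of its charge and nucleophile at 0.164% of its own, while protonated nucleophile holds 0.241 equiv, beside a stall level of 0.800 equiv. Noon ends at 86.1% with a stall level of 0.925 equiv; at its end protonated nucleophile holds 0.130 equiv and the protic impurity still stands at 47.3% of its charge. In a flask like noon with 0.440 equiv of nucleophile, half the sum exceeds the charge, so the stall level is 0.440 equiv; that flask reaches 40.4%, with free base at 18.0% of its charge.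

(The earlier runs and the new flask are calculated for an exercise, noise included.)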